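Disconnection of O1–C2 and C3–C4 (oxolane numbered O1, C2 aryl, C3 CH2OH, C4 aroyl, C5) splits the ring into a three-atom O1/C5/C4 piece and a two-carbon C2/C3 piece. With the aroyl carbon disguised as a 1-arylvinyl group, the first piece is a racemic vinyl epoxide; the second is a benzylidene malonate. One palladium-catalysed formal [3+2] cycloaddition joins them: it closes the oxolane, makes both ring bonds and sets C2 and C4 (2,4-cis) under ligand control. The geminal diester leaves C3 to a later thermodynamic protonation, and the alkene is cleaved to the ketone near the end. Both partners come from O-benzylisovanillin.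

Key step: step 5

Assumption: the sense of induction of the diphosphine cannot be predicted with certainty, so the required BINAP enantiomer is to be established on a first run; 1 is taken as a catalogue compound, and all locants follow the oxolane numbering above.

Step 1
Reactants: 1 3-benzyloxy-4-methoxybenzaldehyde (O-benzylisovanillin); 2 dimethyl malonate
Product: 3 dimethyl 2-[(3-benzyloxy-4-methoxyphenyl)methylidene]propanedioate
Conditions: piperidine (cat.), AcOH (cat.), toluene, reflux, Dean–Stark
Reagents that add atoms: none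
Why: Knoevenagel condensation, in which the piperidine-derived iminium ion of 1 is attacked by the malonate and azeotropic removal of water drives the electron-rich aldehyde to the arylidene malonate.

Step 2
Reactants: 1 3-benzyloxy-4-methoxybenzaldehyde
Product: 5 2-(3-benzyloxy-4-methoxyphenyl)acetaldehyde, via methyl enol ether 4 (not isolated)
Conditions: MeOCH2PPh3Cl, KOtBu, THF, 0 °C to rt; then 2 M HCl, THF, 50 °C
Reagents that add atoms: (methoxymethyl)triphenylphosphonium chloride, COC[P+](c1ccccc1)(c1ccccc1)c1ccccc1.[Cl-]; water, O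
Why: Wittig olefination with the methoxymethylidene ylide gives the enol ether, whose acid hydrolysis should release the one-carbon-homologated aldehyde while the benzyl and methyl aryl ethers stay inert to dilute acid.

Step 3
Reactants: 5 2-(3-benzyloxy-4-methoxyphenyl)acetaldehyde
Product: 7 2-(3-benzyloxy-4-methoxyphenyl)prop-2-enal, via Mannich base 6 (not isolated)
Conditions: Eschenmoser's salt (Me2N=CH2 I), Et3N, CH2Cl2, rt; product kept cold and used at once
Reagents that add atoms: N,N-dimethylmethylideneiminium iodide (Eschenmoser's salt), C=[N+](C)C.[I-]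
Why: Eschenmoser methylenation, a Mannich reaction of the readily enolised arylacetaldehyde with the preformed iminium salt followed by base-induced β-elimination of dimethylamine, which conjugation with the aryl ring and the formyl group makes easy.

Step 4
Reactants: 7 2-(3-benzyloxy-4-methoxyphenyl)prop-2-enal
Product: 8 rac-2-[1-(3-benzyloxy-4-methoxyphenyl)ethenyl]oxirane
Conditions: Me3SI, n-BuLi, THF, −10 °C to rt
Reagents that add atoms: trimethylsulfonium iodide, C[S+](C)C.[I-]
Why: Corey–Chaykovsky epoxidation, in which the unstabilised sulfonium methylide adds irreversibly to the carbonyl carbon and the betaine closes to the oxirane, so the enal should give the 2-alkenyloxirane and not a cyclopropane; the racemate is what step 5 requires.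

Step 5
Reactants: 3 dimethyl 2-[(3-benzyloxy-4-methoxyphenyl)methylidene]propanedioate; 8 rac-2-[1-(3-benzyloxy-4-methoxyphenyl)ethenyl]oxirane
Product: 9 dimethyl (2R,4S)-2-(3-benzyloxy-4-methoxyphenyl)-4-[1-(3-benzyloxy-4-methoxyphenyl)ethenyl]oxolane-3,3-dicarboxylate (2,4-cis)
Conditions: Pd2(dba)3·CHCl3 (2.5 mol%), BINAP (6 mol%) of the handedness that delivers (2R,4S)-9, THF, 40 °C; 8 (1.5 equiv) added slowly
Reagents that add atoms: none
Why: Zerovalent palladium ionises the allylic C–O bond of racemic 8 with inversion to a 2-aryl-π-allylpalladium alkoxide; the alkoxide adds reversibly to the benzylidene carbon of 3 (O1–C2), and the malonate carbanion so formed attacks the neighbouring allyl terminus anti to the metal (C3–C4), releasing the catalyst. The closest known reaction type is the palladium-catalysed formal [3+2] cycloaddition of 2-alkenyloxiranes with doubly activated alkenes, run as a dynamic kinetic asymmetric transformation with a chiral diphosphine; enones of comparable electrophilicity are accepted in such reactions. The oxolane is closed by 5-exo attack of the carbanion on the proximal allyl carbon, an irreversible step because a dimethyl malonate anion is not expelled again by the catalyst. C4 is controlled by the ligand, which selects one of the two allyl faces while they interconvert by η3–η1–η3 slippage through the unsubstituted CH2 terminus; C2 is controlled relative to C4 by the envelope transition state that keeps the aryl and the arylvinyl group pseudo-equatorial, the reversible oxa-Michael step feeding this pathway, so that 2,4-cis 9 should predominate. The step needs five- over seven-membered closure, 2,4-cis and facial selectivity, and capture of the zwitterion before it isomerises to a dienol or enal; the short tether, the soft stabilised carbanion, the ligand and slow addition of 8 to concentrated 3 should secure these. Any 2,4-trans isomer is removed here by chromatography, because C2 cannot be corrected later.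

Step 6
Reactants: 9 dimethyl (2R,4S)-2-(3-benzyloxy-4-methoxyphenyl)-4-[1-(3-benzyloxy-4-methoxyphenyl)ethenyl]oxolane-3,3-dicarboxylate
Product: 11 methyl (2S,3S,4R)-2-(3-benzyloxy-4-methoxyphenyl)-4-[1-(3-benzyloxy-4-methoxyphenyl)ethenyl]oxolane-3-carboxylate (2,3-trans and 3,4-trans), via C3-epimeric monoester 10 (not isolated)
Conditions: LiCl, H2O, DMSO, 150 °C; then crude 10, NaOMe (0.3 equiv), MeOH, 50 °C
Reagents that add atoms: none
Why: Krapcho dealkoxycarbonylation (chloride attack on an ester methyl group, loss of CO2, protonation of the ester enolate) followed by methoxide-mediated enolisation, which should equilibrate C3 to the isomer with the ester trans to both the C2 aryl and the C4 alkenyl group, while C2 and C4 carry no acidic hydrogen and stay untouched.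

Step 7
Reactants: 11 methyl (2S,3S,4R)-2-(3-benzyloxy-4-methoxyphenyl)-4-[1-(3-benzyloxy-4-methoxyphenyl)ethenyl]oxolane-3-carboxylate
Product: 12 [(2S,3R,4R)-2-(3-benzyloxy-4-methoxyphenyl)-4-[1-(3-benzyloxy-4-methoxyphenyl)ethenyl]oxolan-3-yl]methanol
Conditions: LiAlH4, THF, 0 °C
Reagents that add atoms: none
Why: Hydride reduction of the methyl ester to the primary alcohol, which leaves the isolated alkene, the ethers and all three stereocentres unchanged.

Step 8
Reactants: 12 [(2S,3R,4R)-2-(3-benzyloxy-4-methoxyphenyl)-4-[1-(3-benzyloxy-4-methoxyphenyl)ethenyl]oxolan-3-yl]methanol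
Product: 14 (2S,3R,4S)-4-(3-benzyloxy-4-methoxybenzoyl)-2-(3-benzyloxy-4-methoxyphenyl)-3-(hydroxymethyl)oxolane, via 1,2-diol 13 (not isolated)
Conditions: OsO4 (2 mol%), NaIO4, 2,6-lutidine, 1,4-dioxane/H2O (3:1), rt
Reagents that add atoms: osmium tetroxide (catalytic oxygen carrier), O=[Os](=O)(=O)=O; sodium periodate (stoichiometric oxygen source), [Na+].[O-]I(=O)(=O)=O
Why: Lemieux–Johnson oxidation, in which OsO4 dihydroxylates the electron-rich 1,1-disubstituted alkene and NaIO4 cleaves the diol to the aryl ketone and formaldehyde, the non-basic medium leaving the now enolisable C4 in its trans (and thermodynamically preferred) configuration.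

Step 9
Reactants: 14 (2S,3R,4S)-4-(3-benzyloxy-4-methoxybenzoyl)-2-(3-benzyloxy-4-methoxyphenyl)-3-(hydroxymethyl)oxolane
Product: 15 (2S,3R,4S)-4-(3-hydroxy-4-methoxybenzoyl)-2-(3-hydroxy-4-methoxyphenyl)-3-(hydroxymethyl)oxolane (CNP0234761.1)
Conditions: H2 (1 atm), 10% Pd/C, EtOAc, rt, stopped after uptake of two equivalents
Reagents that add atoms: none
Why: Catalytic hydrogenolysis of the two aryl benzyl ethers, which under neutral conditions should be faster than reduction of the electron-rich aryl ketone or cleavage of the cyclic benzylic C2–O1 bond.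

Compound list
1 | 3-benzyloxy-4-methoxybenzaldehyde (O-benzylisovanillin) | COc1ccc(C=O)cc1OCc1ccccc1 | starting material
2 | dimethyl malonate | COC(=O)CC(=O)OC | starting material
3 | dimethyl 2-[(3-benzyloxy-4-methoxyphenyl)methylidene]propanedioate | COC(=O)C(=Cc1ccc(OC)c(OCc2ccccc2)c1)C(=O)OC | intermediate
4 | 2-benzyloxy-1-methoxy-4-(2-methoxyethenyl)benzene, E/Z mixture | COC=Cc1ccc(OC)c(OCc2ccccc2)c1 | intermediate
5 | 2-(3-benzyloxy-4-methoxyphenyl)acetaldehyde | O=CCc1ccc(OC)c(OCc2ccccc2)c1 | intermediate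
6 | rac-2-(3-benzyloxy-4-methoxyphenyl)-3-(dimethylamino)propanal | CN(C)CC(C=O)c1ccc(OC)c(OCc2ccccc2)c1 | intermediate
7 | 2-(3-benzyloxy-4-methoxyphenyl)prop-2-enal | C=C(C=O)c1ccc(OC)c(OCc2ccccc2)c1 | intermediate
8 | rac-2-[1-(3-benzyloxy-4-methoxyphenyl)ethenyl]oxirane | C=C(c1ccc(OC)c(OCc2ccccc2)c1)C1CO1 | intermediate
9 | dimethyl (2R,4S)-2-(3-benzyloxy-4-methoxyphenyl)-4-[1-(3-benzyloxy-4-methoxyphenyl)ethenyl]oxolane-3,3-dicarboxylate, 2,4-cis | C=C(c1ccc(OC)c(OCc2ccccc2)c1)[C@@H]1CO[C@H](c2ccc(OC)c(OCc3ccccc3)c2)C1(C(=O)OC)C(=O)OC | intermediate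
10 | methyl (2S,4R)-2-(3-benzyloxy-4-methoxyphenyl)-4-[1-(3-benzyloxy-4-methoxyphenyl)ethenyl]oxolane-3-carboxylate, mixture of C3 epimers | C=C(c1ccc(OC)c(OCc2ccccc2)c1)[C@@H]1CO[C@H](c2ccc(OC)c(OCc3ccccc3)c2)C1C(=O)OC | intermediate
11 | methyl (2S,3S,4R)-2-(3-benzyloxy-4-methoxyphenyl)-4-[1-(3-benzyloxy-4-methoxyphenyl)ethenyl]oxolane-3-carboxylate, 2,3-trans and 3,4-trans | C=C(c1ccc(OC)c(OCc2ccccc2)c1)[C@@H]1CO[C@H](c2ccc(OC)c(OCc3ccccc3)c2)[C@H]1C(=O)OC | intermediate
12 | [(2S,3R,4R)-2-(3-benzyloxy-4-methoxyphenyl)-4-[1-(3-benzyloxy-4-methoxyphenyl)ethenyl]oxolan-3-yl]methanol | C=C(c1ccc(OC)c(OCc2ccccc2)c1)[C@@H]1CO[C@H](c2ccc(OC)c(OCc3ccccc3)c2)[C@H]1CO | intermediate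
13 | (2S,3R,4S)-2-(3-benzyloxy-4-methoxyphenyl)-4-[1-(3-benzyloxy-4-methoxyphenyl)-1,2-dihydroxyethyl]-3-(hydroxymethyl)oxolane, both carbinol epimers | OCC(O)(c1ccc(OC)c(OCc2ccccc2)c1)[C@@H]1CO[C@H](c2ccc(OC)c(OCc3ccccc3)c2)[C@H]1CO | intermediate
14 | (2S,3R,4S)-4-(3-benzyloxy-4-methoxybenzoyl)-2-(3-benzyloxy-4-methoxyphenyl)-3-(hydroxymethyl)oxolane | O=C(c1ccc(OC)c(OCc2ccccc2)c1)[C@@H]1CO[C@H](c2ccc(OC)c(OCc3ccccc3)c2)[C@H]1CO | intermediate
15 | (2S,3R,4S)-4-(3-hydroxy-4-methoxybenzoyl)-2-(3-hydroxy-4-methoxyphenyl)-3-(hydroxymethyl)oxolane, all-trans at C3, 2,4-cis | COc1ccc(C(=O)[C@@H]2CO[C@H](c3ccc(OC)c(O)c3)[C@H]2CO)cc1O | target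

Total step count: 9. Longest linear sequence: 8 steps (1 → 5 → 7 → 8 → 9 → 11 → 12 → 14 → 15; step 1 is the convergent branch).

Steps most likely to fail

Step 5. The oxa-Michael addition to the electron-rich, only moderately electrophilic arylidene malonate may be too slow. The zwitterion would then drain away by proton transfer to a dienol or enal and by oligomerisation, or facial and 2,4-selectivity may be poor. The fallback raises the electrophilicity of the acceptor and sets out from 1 and 8. Aldehyde 1 is condensed with Meldrum's acid (water, 75 °C) to 5-[(3-benzyloxy-4-methoxyphenyl)methylidene]-2,2-dimethyl-1,3-dioxane-4,6-dione F1. The same Pd2(dba)3·CHCl3/BINAP cycloaddition with 8 should then give the spiro adduct (1R,4S)-1-(3-benzyloxy-4-methoxyphenyl)-4-[1-(3-benzyloxy-4-methoxyphenyl)ethenyl]-8,8-dimethyl-2,7,9-trioxaspiro[4.5]decane-6,10-dione F2. NaOMe in MeOH opens the dioxanedione with loss of acetone to (2R,4S)-2-(3-benzyloxy-4-methoxyphenyl)-4-[1-(3-benzyloxy-4-methoxyphenyl)ethenyl]-3-(methoxycarbonyl)oxolane-3-carboxylic acid F3. Its free acid is decarboxylated in DMSO at 120 °C, and the route is rejoined at 10, which step 6 equilibrates to 11.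

Step 6. At 150 °C chloride may also dealkylate the aryl methyl ethers, or the ester enolate may expel the ring oxygen by β-elimination and open the oxolane. The fallback replaces nucleophilic dealkylation by hydrolysis and sets out from 9. KOH in MeOH/H2O at reflux gives (2R,4S)-2-(3-benzyloxy-4-methoxyphenyl)-4-[1-(3-benzyloxy-4-methoxyphenyl)ethenyl]oxolane-3,3-dicarboxylic acid F4, which has no enolisable hydrogen. Decarboxylation in pyridine at 100 °C gives (2S,4R)-2-(3-benzyloxy-4-methoxyphenyl)-4-[1-(3-benzyloxy-4-methoxyphenyl)ethenyl]oxolane-3-carboxylic acid F5 as C3 epimers. Methylation (MeI, K2CO3, DMF) returns to the route at 10, which is equilibrated to 11 as before.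

Step 4. Under the strongly basic ylide conditions the 2-arylacrolein may polymerise, dimerise or suffer conjugate addition before the carbonyl group is attacked. The fallback avoids the enal and the arylacetaldehyde altogether and sets out from 1. Vinylmagnesium bromide (THF, 0 °C) gives rac-1-(3-benzyloxy-4-methoxyphenyl)prop-2-en-1-ol F6. MnO2 (CH2Cl2) oxidises it to 1-(3-benzyloxy-4-methoxyphenyl)prop-2-en-1-one F7. Nucleophilic epoxidation (t-BuOOH, DBU, CH2Cl2) gives rac-(3-benzyloxy-4-methoxyphenyl)(oxiran-2-yl)methanone F8. Wittig methylenation (Ph3PCH3Br, KOtBu, THF, 0 °C) comes back to the route at 8.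

Further compounds
F1 | step 5 | 5-[(3-benzyloxy-4-methoxyphenyl)methylidene]-2,2-dimethyl-1,3-dioxane-4,6-dione | CC1(C)OC(=O)C(=Cc2ccc(OC)c(OCc3ccccc3)c2)C(=O)O1
F2 | step 5 | (1R,4S)-1-(3-benzyloxy-4-methoxyphenyl)-4-[1-(3-benzyloxy-4-methoxyphenyl)ethenyl]-8,8-dimethyl-2,7,9-trioxaspiro[4.5]decane-6,10-dione | C=C(c1ccc(OC)c(OCc2ccccc2)c1)[C@@H]1CO[C@H](c2ccc(OC)c(OCc3ccccc3)c2)C12C(=O)OC(C)(C)OC2=O
F3 | step 5 | (2R,4S)-2-(3-benzyloxy-4-methoxyphenyl)-4-[1-(3-benzyloxy-4-methoxyphenyl)ethenyl]-3-(methoxycarbonyl)oxolane-3-carboxylic acid, C3 epimers | C=C(c1ccc(OC)c(OCc2ccccc2)c1)[C@@H]1CO[C@H](c2ccc(OC)c(OCc3ccccc3)c2)C1(C(=O)O)C(=O)OC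
F4 | step 6 | (2R,4S)-2-(3-benzyloxy-4-methoxyphenyl)-4-[1-(3-benzyloxy-4-methoxyphenyl)ethenyl]oxolane-3,3-dicarboxylic acid | C=C(c1ccc(OC)c(OCc2ccccc2)c1)[C@@H]1CO[C@H](c2ccc(OC)c(OCc3ccccc3)c2)C1(C(=O)O)C(=O)O
F5 | step 6 | (2S,4R)-2-(3-benzyloxy-4-methoxyphenyl)-4-[1-(3-benzyloxy-4-methoxyphenyl)ethenyl]oxolane-3-carboxylic acid, C3 epimers | C=C(c1ccc(OC)c(OCc2ccccc2)c1)[C@@H]1CO[C@H](c2ccc(OC)c(OCc3ccccc3)c2)C1C(=O)O
F6 | step 4 | rac-1-(3-benzyloxy-4-methoxyphenyl)prop-2-en-1-ol | C=CC(O)c1ccc(OC)c(OCc2ccccc2)c1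
F7 | step 4 | 1-(3-benzyloxy-4-methoxyphenyl)prop-2-en-1-one | C=CC(=O)c1ccc(OC)c(OCc2ccccc2)c1
F8 | step 4 | rac-(3-benzyloxy-4-methoxyphenyl)(oxiran-2-yl)methanone | O=C(C1CO1)c1ccc(OC)c(OCc2ccccc2)c1
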